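The plan rests on opening ring B at C7–C8 (guaiane numbering: ring A is C1–C5, ring B is C1 and C5–C10, the alkene is C1=C10, C11 is the carbinol carbon on C7). Once C11 is taken back to the ester level, the C8 oxygen sits β to that carbonyl across C7, which marks C7–C8 as a retro-aldol site. One samarium Reformatsky reaction then makes this bond, closes ring B and sets C7 and C8. Its precursor is a cis-4,5-disubstituted cyclopentane whose Z tetrasubstituted exocyclic C1=C10 alkene holds the CH2CHO arm (C9, C8) and the C5 arm ending in the α-bromo ester (C6, C7, C11) on one side.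

Key step: step 17

Assumption: (2R,3E)-pent-3-en-2-ol 5 is taken as a purchasable enantioenriched alcohol (otherwise from the racemate by enzymatic resolution); its carbinol centre is the only source of absolute configuration, because an achiral but-2-enyl ester would give racemic C4/C5.

Remark: TBS = tert-butyldimethylsilyl, TMS = trimethylsilyl. Oxan-2-yl ethers 16–28 are acetal epimer mixtures and 28–30 are C7 bromide epimer mixtures; both elements vanish in steps 15 and 17. Aldehyde 30 is unmasked last because a β,γ-unsaturated aldehyde isomerises easily.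

Step 1
Reactants: 1 oxan-2-one
Product: 4 5-(TBS-oxy)pentanoic acid, via sodium 5-hydroxypentanoate 2 (not isolated), via bis-silyl compound 3 (not isolated)
Conditions: NaOH, H2O/MeOH, 60 °C, evaporate; TBSCl, imidazole, DMF, rt; K2CO3, MeOH/THF/H2O, rt; 1 M HCl to pH 4, 0 °C
Reagents that add atoms: sodium hydroxide, [Na+].[OH-]; tert-butyl(chloro)dimethylsilane, CC(C)(C)[Si](C)(C)Cl
Why: Lactone saponification followed by exhaustive silylation and carbonate hydrolysis of the labile silyl ester (the silyl ether is stable to carbonate) should leave the acid with the C11 oxygen protected.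

Step 2
Reactants: 4 5-(TBS-oxy)pentanoic acid, 5 (2R,3E)-pent-3-en-2-ol
Product: 6 (2R,3E)-pent-3-en-2-yl 5-(TBS-oxy)pentanoate
Conditions: DCC, DMAP (cat.), CH2Cl2, 0 °C to rt
Reagents that add atoms: none
Why: Steglich esterification acylates the secondary allylic alcohol at oxygen, so the carbinol stereocentre and the E alkene are not touched.

Step 3
Reactants: 6 (2R,3E)-pent-3-en-2-yl 5-(TBS-oxy)pentanoate
Product: 9 (2S,3S,4E)-2-[3-(TBS-oxy)propyl]-3-methylhex-4-en-1-ol, via silyl ketene acetal 7 (not isolated), via trimethylsilyl ester 8 (not isolated)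
Conditions: LiN(i-Pr)2, THF, −78 °C; TMSCl/Et3N, −78 °C to rt then 50 °C; LiAlH4, 0 °C to rt
Reagents that add atoms: none
Why: In this Ireland–Claisen rearrangement kinetic enolisation in THF gives the (E)-ketene silyl acetal, which reorganises through a chair with the carbinol methyl equatorial, so the (R)-carbinol centre is transferred into C5 (S) and C4 (S) in the anti relationship with an E alkene, and LiAlH4 then reduces the silyl ester in the same flask.

Step 4
Reactants: 9 (2S,3S,4E)-2-[3-(TBS-oxy)propyl]-3-methylhex-4-en-1-ol, 10 ethene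
Product: 11 (2S,3S)-2-[3-(TBS-oxy)propyl]-3-methylpent-4-en-1-ol
Conditions: ethene (1–5 bar), second-generation Hoveyda–Grubbs catalyst RuCl2(=CH-o-i-PrOC6H4)(H2IMes) (5 mol %), CH2Cl2, 40 °C
Reagents that add atoms: none
Why: Ethenolysis (olefin cross-metathesis with ethene) should trim the propenyl group to the vinyl group, driven by excess ethene and loss of propene, without involving either stereocentre.

Step 5
Reactants: 11 (2S,3S)-2-[3-(TBS-oxy)propyl]-3-methylpent-4-en-1-ol
Product: 12 (2S,3S)-2-[3-(TBS-oxy)propyl]-3-methylpent-4-enal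
Conditions: Dess–Martin periodinane, NaHCO3, CH2Cl2, 0 °C to rt
Reagents that add atoms: none
Why: Buffered Dess–Martin oxidation should give the α-branched aldehyde (C1) without epimerising C5.

Step 6
Reactants: 12 (2S,3S)-2-[3-(TBS-oxy)propyl]-3-methylpent-4-enal
Product: 13 (3S,4S)-3-[3-(TBS-oxy)propyl]-4-methylhex-5-en-1-yne
Conditions: dimethyl (1-diazo-2-oxopropyl)phosphonate, K2CO3, MeOH, 0 °C to rt
Reagents that add atoms: dimethyl (1-diazo-2-oxopropyl)phosphonate, COP(=O)(OC)C(=[N+]=[N-])C(C)=O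
Why: Seyferth–Gilbert homologation in its Ohira–Bestmann form adds C10 and turns the aldehyde into the terminal alkyne under carbonate/methanol conditions mild enough to keep the α-stereocentre C5.

Step 7
Reactants: 13 (3S,4S)-3-[3-(TBS-oxy)propyl]-4-methylhex-5-en-1-yne, 14 2-(2-bromoethoxy)oxane
Product: 16 2-{[(5S,6S)-5-[3-(TBS-oxy)propyl]-6-methyloct-7-en-3-yn-1-yl]oxy}oxane, via lithium acetylide 15 (not isolated)
Conditions: n-BuLi, THF, −78 °C; 14, DMPU, −78 °C to rt
Reagents that add atoms: none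
Why: Acetylide alkylation (SN2 on the primary bromide in THF/DMPU) attaches C9 and C8 with the C8 oxygen already masked as an acetal that cannot undergo silyl migration to carbon in the later organolithium step.

Step 8
Reactants: 16 2-{[(5S,6S)-5-[3-(TBS-oxy)propyl]-6-methyloct-7-en-3-yn-1-yl]oxy}oxane
Product: 18 (3S,4S)-4-[3-(TBS-oxy)propyl]-3-methyl-8-(oxan-2-yloxy)oct-5-yn-1-ol, via alkyl-9-BBN adduct 17 (not isolated)
Conditions: 9-BBN, THF, 0 °C to rt; NaOH, H2O2, 0 °C to rt
Reagents that add atoms: hydrogen peroxide, OO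
Why: Hydroboration–oxidation with 9-BBN should attack the terminal alkene much faster than the internal alkyne and place oxygen on the terminal carbon C2.

Step 9
Reactants: 18 (3S,4S)-4-[3-(TBS-oxy)propyl]-3-methyl-8-(oxan-2-yloxy)oct-5-yn-1-ol
Product: 19 2-{[(5S,6S)-5-[3-(TBS-oxy)propyl]-8-iodo-6-methyloct-3-yn-1-yl]oxy}oxane
Conditions: I2, PPh3, imidazole, CH2Cl2, 0 °C to rt
Reagents that add atoms: iodine, II
Why: Appel-type iodination converts the primary alcohol into the primary iodide by SN2 under imidazole buffering that spares the silyl ether and the acetal.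

Step 10
Reactants: 19 2-{[(5S,6S)-5-[3-(TBS-oxy)propyl]-8-iodo-6-methyloct-3-yn-1-yl]oxy}oxane, 20 iodomethane
Product: 23 tert-butyldimethyl(3-{(1S,2Z,5S)-5-methyl-2-[4-(oxan-2-yloxy)butan-2-ylidene]cyclopentyl}propoxy)silane, via primary alkyllithium 21 (not isolated), via vinyllithium 22 (not isolated)
Conditions: t-BuLi (2.2 equiv), n-pentane/Et2O 3:2, −78 °C; warm to rt, 1 h; THF, MeI, −78 °C to rt
Reagents that add atoms: none
Why: Lithium–iodine exchange followed by 5-exo-dig intramolecular carbolithiation of the alkyne (anionic cyclisation of a 5-hexynyllithium) is a syn addition, so C2 and lithium become cis on C1=C10, and methylation of the configurationally stable vinyllithium with retention should fix the Z alkene (methyl cis to C2, C9 cis to C5) while C4 and C5 stay as set.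

Step 11
Reactants: 23 tert-butyldimethyl(3-{(1S,2Z,5S)-5-methyl-2-[4-(oxan-2-yloxy)butan-2-ylidene]cyclopentyl}propoxy)silane
Product: 24 3-{(1S,2Z,5S)-5-methyl-2-[4-(oxan-2-yloxy)butan-2-ylidene]cyclopentyl}propan-1-ol
Conditions: Bu4NF, THF, 0 °C to rt
Reagents that add atoms: none
Why: Fluoride-mediated desilylation frees the C11 alcohol while the oxanyl acetal on the C8 oxygen is inert to fluoride.

Step 12
Reactants: 24 3-{(1S,2Z,5S)-5-methyl-2-[4-(oxan-2-yloxy)butan-2-ylidene]cyclopentyl}propan-1-ol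
Product: 25 3-{(1S,2Z,5S)-5-methyl-2-[4-(oxan-2-yloxy)butan-2-ylidene]cyclopentyl}propanoic acid
Conditions: TEMPO (cat.), PhI(OAc)2, MeCN/H2O (pH 7 buffer), rt
Reagents that add atoms: water, O
Why: Nitroxyl-catalysed oxidation with PhI(OAc)2 in aqueous acetonitrile takes the primary alcohol through the aldehyde hydrate to the acid without chlorine oxidants that could attack the tetrasubstituted alkene.

Step 13
Reactants: 25 3-{(1S,2Z,5S)-5-methyl-2-[4-(oxan-2-yloxy)butan-2-ylidene]cyclopentyl}propanoic acid, 20 iodomethane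
Product: 26 methyl 3-{(1S,2Z,5S)-5-methyl-2-[4-(oxan-2-yloxy)butan-2-ylidene]cyclopentyl}propanoate
Conditions: MeI, K2CO3, DMF, rt
Reagents that add atoms: none
Why: O-Alkylation of the carboxylate (SN2 on iodomethane) gives the methyl ester under non-acidic conditions that keep the acetal.

Step 14
Reactants: 26 methyl 3-{(1S,2Z,5S)-5-methyl-2-[4-(oxan-2-yloxy)butan-2-ylidene]cyclopentyl}propanoate
Product: 28 methyl 2-bromo-3-{(1S,2Z,5S)-5-methyl-2-[4-(oxan-2-yloxy)butan-2-ylidene]cyclopentyl}propanoate, via ketene silyl acetal 27 (not isolated)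
Conditions: LiN(i-Pr)2, TMSCl, THF, −78 °C; NBS, −78 to 0 °C
Reagents that add atoms: N-bromosuccinimide, O=C1CCC(=O)N1Br
Why: α-Bromination of the ester through its ketene silyl acetal should be selective because the acetal reacts with NBS at −78 °C far faster than the tetrasubstituted alkene, and the new C7 centre may form as both epimers since it is erased in step 17.

Step 15
Reactants: 28 methyl 2-bromo-3-{(1S,2Z,5S)-5-methyl-2-[4-(oxan-2-yloxy)butan-2-ylidene]cyclopentyl}propanoate
Product: 29 methyl 2-bromo-3-[(1S,2Z,5S)-2-(4-hydroxybutan-2-ylidene)-5-methylcyclopentyl]propanoate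
Conditions: PPTS (cat.), MeOH, 40 °C
Reagents that add atoms: none
Why: Acid-catalysed transacetalisation to methanol removes the oxanyl group under conditions too mild to solvolyse the α-bromo ester or move the alkene.

Step 16
Reactants: 29 methyl 2-bromo-3-[(1S,2Z,5S)-2-(4-hydroxybutan-2-ylidene)-5-methylcyclopentyl]propanoate
Product: 30 methyl 2-bromo-3-[(1S,2Z,5S)-5-methyl-2-(4-oxobutan-2-ylidene)cyclopentyl]propanoate
Conditions: Dess–Martin periodinane, NaHCO3, CH2Cl2, 0 °C; used at once
Reagents that add atoms: none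
Why: Buffered Dess–Martin oxidation should deliver the C8 aldehyde without acid or base strong enough to pull the C1=C10 alkene into conjugation.

Step 17
Reactants: 30 methyl 2-bromo-3-[(1S,2Z,5S)-5-methyl-2-(4-oxobutan-2-ylidene)cyclopentyl]propanoate
Product: 32 methyl (3S,3aS,5S,6S)-6-hydroxy-3,8-dimethyl-1,2,3,3a,4,5,6,7-octahydroazulene-5-carboxylate, via samarium enolate 31 (not isolated)
Conditions: SmI2 (2.5 equiv, 0.1 M in THF), −78 °C, slow addition of 30 to 0.005 M; aq. NH4Cl
Reagents that add atoms: none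
Why: Divalent samarium delivers two electrons in succession to the carbon–bromine bond at C7, so both bromide epimers of 30 collapse to one trivalent samarium ester enolate, which attacks the C8 aldehyde within a six-membered samarium chelate of Zimmerman–Traxler type. The closest known reaction type is the SmI2-mediated intramolecular Reformatsky reaction used to close medium-sized carbocycles and lactones. Ring B closes in a 7-(enolexo)-exo-trig mode, the Z C1=C10 alkene and the cis arrangement at C4/C5 keeping C7 and C8 within bonding distance. C7 and C8 should come out trans because the ring bonds C7–C6 and C8–C9 both sit pseudo-equatorial on the chelate ring, which puts the ester carbon and the oxygen on opposite faces of ring B, and the sense relative to C5 (H7 on the face of H5) should follow from the ester carbon taking a pseudo-equatorial site on the forming ring. The step needs chemoselectivity for C–Br over the aldehyde and ring closure over intermolecular aldol addition: the α-bromo ester is the most easily reduced group in 30 at −78 °C without HMPA, and slow addition at high dilution favours the intramolecular path.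

Step 18
Reactants: 32 methyl (3S,3aS,5S,6S)-6-hydroxy-3,8-dimethyl-1,2,3,3a,4,5,6,7-octahydroazulene-5-carboxylate
Product: 33 (3S,3aS,5S,6S)-5-(2-hydroxypropan-2-yl)-3,8-dimethyl-1,2,3,3a,4,5,6,7-octahydroazulen-6-ol
Conditions: CeCl3, MeMgBr (5 equiv), THF, −78 to 0 °C
Reagents that add atoms: methylmagnesium bromide, C[Mg]Br
Why: Double Grignard addition to the ester gives the C11 dimethylcarbinol, with CeCl3 suppressing enolisation at C7 and retro-aldol cleavage of the C8 alkoxide so that C7 and C8 are kept.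

Step 19
Reactants: 34 (2E)-3-(4-hydroxyphenyl)prop-2-enoic acid
Product: 36 (2E)-3-[4-(TBS-oxy)phenyl]prop-2-enoic acid, via bis-silyl coumarate 35 (not isolated)
Conditions: TBSCl, imidazole, DMF, rt; AcOH/THF/H2O 3:1:1, rt
Reagents that add atoms: tert-butyl(chloro)dimethylsilane, CC(C)(C)[Si](C)(C)Cl
Why: Silylation of phenol and acid followed by mild aqueous-acid hydrolysis of the silyl ester (the aryl silyl ether is stable to it) gives the phenol-protected acid.

Step 20
Reactants: 33 (3S,3aS,5S,6S)-5-(2-hydroxypropan-2-yl)-3,8-dimethyl-1,2,3,3a,4,5,6,7-octahydroazulen-6-ol, 36 (2E)-3-[4-(TBS-oxy)phenyl]prop-2-enoic acid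
Product: 37 (3S,3aS,5S,6S)-5-(2-hydroxypropan-2-yl)-3,8-dimethyl-1,2,3,3a,4,5,6,7-octahydroazulen-6-yl (2E)-3-[4-(TBS-oxy)phenyl]prop-2-enoate
Conditions: DCC, DMAP, CH2Cl2, 0 °C to rt
Reagents that add atoms: none
Why: Steglich esterification should acylate only the secondary C8 hydroxyl, the tertiary C11 hydroxyl being too hindered, and C8 keeps its configuration because its C–O bond is not broken.

Step 21
Reactants: 37 (3S,3aS,5S,6S)-5-(2-hydroxypropan-2-yl)-3,8-dimethyl-1,2,3,3a,4,5,6,7-octahydroazulen-6-yl (2E)-3-[4-(TBS-oxy)phenyl]prop-2-enoate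
Product: 38 (3S,3aS,5S,6S)-5-(2-hydroxypropan-2-yl)-3,8-dimethyl-1,2,3,3a,4,5,6,7-octahydroazulen-6-yl (2E)-3-(4-hydroxyphenyl)prop-2-enoate
Conditions: Bu4NF, AcOH, THF, 0 °C
Reagents that add atoms: none
Why: Fluoride cleaves the aryl silyl ether quickly, and acetic acid buffering keeps the phenoxide from cleaving or shifting the C8 ester.

Compound list
1 | oxan-2-one | O=C1CCCCO1 | starting material
2 | sodium 5-hydroxypentanoate | [Na+].[O-]C(=O)CCCCO | intermediate
3 | TBS 5-(TBS-oxy)pentanoate | CC(C)(C)[Si](C)(C)OCCCCC(=O)O[Si](C)(C)C(C)(C)C | intermediate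
4 | 5-(TBS-oxy)pentanoic acid | CC(C)(C)[Si](C)(C)OCCCCC(=O)O | intermediate
5 | (2R,3E)-pent-3-en-2-ol | C/C=C/[C@@H](C)O | starting material
6 | (2R,3E)-pent-3-en-2-yl 5-(TBS-oxy)pentanoate | C/C=C/[C@@H](C)OC(=O)CCCCO[Si](C)(C)C(C)(C)C | intermediate
7 | (E)-ketene trimethylsilyl acetal of 6 | C/C=C/[C@@H](C)O/C(O[Si](C)(C)C)=C\CCCO[Si](C)(C)C(C)(C)C | intermediate
8 | trimethylsilyl (2S,3S,4E)-2-[3-(TBS-oxy)propyl]-3-methylhex-4-enoate | C/C=C/[C@H](C)[C@@H](C(=O)O[Si](C)(C)C)CCCO[Si](C)(C)C(C)(C)C | intermediate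
9 | (2S,3S,4E)-2-[3-(TBS-oxy)propyl]-3-methylhex-4-en-1-ol | C/C=C/[C@H](C)[C@@H](CO)CCCO[Si](C)(C)C(C)(C)C | intermediate
10 | ethene | C=C | starting material
11 | (2S,3S)-2-[3-(TBS-oxy)propyl]-3-methylpent-4-en-1-ol | C=C[C@H](C)[C@@H](CO)CCCO[Si](C)(C)C(C)(C)C | intermediate
12 | (2S,3S)-2-[3-(TBS-oxy)propyl]-3-methylpent-4-enal | C=C[C@H](C)[C@@H](C=O)CCCO[Si](C)(C)C(C)(C)C | intermediate
13 | (3S,4S)-3-[3-(TBS-oxy)propyl]-4-methylhex-5-en-1-yne | C=C[C@H](C)[C@@H](C#C)CCCO[Si](C)(C)C(C)(C)C | intermediate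
14 | 2-(2-bromoethoxy)oxane | BrCCOC1CCCCO1 | starting material
15 | lithium acetylide of 13 | C=C[C@H](C)[C@@H](C#C[Li])CCCO[Si](C)(C)C(C)(C)C | intermediate
16 | 2-{[(5S,6S)-5-[3-(TBS-oxy)propyl]-6-methyloct-7-en-3-yn-1-yl]oxy}oxane | C=C[C@H](C)[C@@H](C#CCCOC1CCCCO1)CCCO[Si](C)(C)C(C)(C)C | intermediate
17 | 9-alkyl-9-borabicyclo[3.3.1]nonane from 16 (boron on C2) | C(C[C@H](C)[C@@H](C#CCCOC1CCCCO1)CCCO[Si](C)(C)C(C)(C)C)B1C2CCCC1CCC2 | intermediate
18 | (3S,4S)-4-[3-(TBS-oxy)propyl]-3-methyl-8-(oxan-2-yloxy)oct-5-yn-1-ol | OCC[C@H](C)[C@@H](C#CCCOC1CCCCO1)CCCO[Si](C)(C)C(C)(C)C | intermediate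
19 | 2-{[(5S,6S)-5-[3-(TBS-oxy)propyl]-8-iodo-6-methyloct-3-yn-1-yl]oxy}oxane | ICC[C@H](C)[C@@H](C#CCCOC1CCCCO1)CCCO[Si](C)(C)C(C)(C)C | intermediate
20 | iodomethane | CI | starting material
21 | primary alkyllithium from 19 (lithium on C2) | [Li]CC[C@H](C)[C@@H](C#CCCOC1CCCCO1)CCCO[Si](C)(C)C(C)(C)C | intermediate
22 | cyclised vinyllithium (lithium on C10, cis to C2) | [Li]/C(CCOC2CCCCO2)=C1\CC[C@H](C)[C@@H]1CCCO[Si](C)(C)C(C)(C)C | intermediate
23 | tert-butyldimethyl(3-{(1S,2Z,5S)-5-methyl-2-[4-(oxan-2-yloxy)butan-2-ylidene]cyclopentyl}propoxy)silane | C/C(CCOC2CCCCO2)=C1\CC[C@H](C)[C@@H]1CCCO[Si](C)(C)C(C)(C)C | intermediate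
24 | 3-{(1S,2Z,5S)-5-methyl-2-[4-(oxan-2-yloxy)butan-2-ylidene]cyclopentyl}propan-1-ol | C/C(CCOC2CCCCO2)=C1\CC[C@H](C)[C@@H]1CCCO | intermediate
25 | 3-{(1S,2Z,5S)-5-methyl-2-[4-(oxan-2-yloxy)butan-2-ylidene]cyclopentyl}propanoic acid | C/C(CCOC2CCCCO2)=C1\CC[C@H](C)[C@@H]1CCC(=O)O | intermediate
26 | methyl 3-{(1S,2Z,5S)-5-methyl-2-[4-(oxan-2-yloxy)butan-2-ylidene]cyclopentyl}propanoate | C/C(CCOC2CCCCO2)=C1\CC[C@H](C)[C@@H]1CCC(=O)OC | intermediate
27 | ketene methyl trimethylsilyl acetal of 26 | C/C(CCOC2CCCCO2)=C1\CC[C@H](C)[C@@H]1CC=C(OC)O[Si](C)(C)C | intermediate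
28 | methyl 2-bromo-3-{(1S,2Z,5S)-5-methyl-2-[4-(oxan-2-yloxy)butan-2-ylidene]cyclopentyl}propanoate (both C7 epimers) | C/C(CCOC2CCCCO2)=C1\CC[C@H](C)[C@@H]1CC(Br)C(=O)OC | intermediate
29 | methyl 2-bromo-3-[(1S,2Z,5S)-2-(4-hydroxybutan-2-ylidene)-5-methylcyclopentyl]propanoate (both C7 epimers) | C/C(CCO)=C1\CC[C@H](C)[C@@H]1CC(Br)C(=O)OC | intermediate
30 | methyl 2-bromo-3-[(1S,2Z,5S)-5-methyl-2-(4-oxobutan-2-ylidene)cyclopentyl]propanoate (both C7 epimers) | C/C(CC=O)=C1\CC[C@H](C)[C@@H]1CC(Br)C(=O)OC | intermediate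
31 | trivalent samarium enolate of 30 | C/C(CC=O)=C1\CC[C@H](C)[C@@H]1CC=C(OC)O[Sm](I)I | intermediate
32 | methyl (3S,3aS,5S,6S)-6-hydroxy-3,8-dimethyl-1,2,3,3a,4,5,6,7-octahydroazulene-5-carboxylate | CC1=C2CC[C@H](C)[C@@H]2C[C@H](C(=O)OC)[C@@H](O)C1 | intermediate
33 | (3S,3aS,5S,6S)-5-(2-hydroxypropan-2-yl)-3,8-dimethyl-1,2,3,3a,4,5,6,7-octahydroazulen-6-ol | CC1=C2CC[C@H](C)[C@@H]2C[C@H](C(C)(C)O)[C@@H](O)C1 | intermediate
34 | (2E)-3-(4-hydroxyphenyl)prop-2-enoic acid | OC(=O)/C=C/c1ccc(O)cc1 | starting material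
35 | TBS (2E)-3-[4-(TBS-oxy)phenyl]prop-2-enoate | CC(C)(C)[Si](C)(C)OC(=O)/C=C/c1ccc(O[Si](C)(C)C(C)(C)C)cc1 | intermediate
36 | (2E)-3-[4-(TBS-oxy)phenyl]prop-2-enoic acid | OC(=O)/C=C/c1ccc(O[Si](C)(C)C(C)(C)C)cc1 | intermediate
37 | (3S,3aS,5S,6S)-5-(2-hydroxypropan-2-yl)-3,8-dimethyl-1,2,3,3a,4,5,6,7-octahydroazulen-6-yl (2E)-3-[4-(TBS-oxy)phenyl]prop-2-enoate | CC1=C2CC[C@H](C)[C@@H]2C[C@H](C(C)(C)O)[C@@H](OC(=O)/C=C/c2ccc(O[Si](C)(C)C(C)(C)C)cc2)C1 | intermediate
38 | (3S,3aS,5S,6S)-5-(2-hydroxypropan-2-yl)-3,8-dimethyl-1,2,3,3a,4,5,6,7-octahydroazulen-6-yl (2E)-3-(4-hydroxyphenyl)prop-2-enoate | CC1=C2CC[C@H](C)[C@@H]2C[C@H](C(C)(C)O)[C@@H](OC(=O)/C=C/c2ccc(O)cc2)C1 | target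

Total step count: 21. Longest linear sequence: 20 steps (steps 1–18, 20 and 21; step 19 is a one-step branch).

Steps most likely to fail

Step 17. The ring closure may show poor facial discrimination (cis aldol from the other enolate geometry, or attack on the other face relative to C5), and ketyl formation at the aldehyde may compete with bromide reduction. The fallback moves stereocontrol from the aldol event to a catalyst-controlled reduction. It sets out from 30: the same closure is run without regard to selectivity and should give the diastereomer mixture methyl (3S,3aS)-6-hydroxy-3,8-dimethyl-1,2,3,3a,4,5,6,7-octahydroazulene-5-carboxylate F1. Dess–Martin oxidation (NaHCO3, CH2Cl2, 0 °C) would convert it into the β-keto ester methyl (3S,3aS)-3,8-dimethyl-6-oxo-1,2,3,3a,4,5,6,7-octahydroazulene-5-carboxylate F2, in which C8 is no longer a stereocentre and C7 epimerises freely. Asymmetric hydrogenation with dynamic kinetic resolution (RuCl2[(S)-binap], H2, CH2Cl2/MeOH, kept neutral to avoid moving the alkene) should then give the trans hydroxy ester with the (S)-carbinol, and the route is rejoined at 32.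

Step 10. Lithium–iodine exchange between vinyllithium 22 and iodomethane, or proton transfer to 22 before alkylation, may leave methyl transfer incomplete. The fallback replaces direct alkylation by cross-coupling. It sets out from 19: after the same exchange and ring closure, 22 is quenched with I2 (−78 °C) to give, with retention, the vinyl iodide tert-butyl(3-{(1S,2E,5S)-2-[1-iodo-3-(oxan-2-yloxy)propylidene]-5-methylcyclopentyl}propoxy)dimethylsilane F3. A Negishi coupling (MeZnCl, Pd(PPh3)4 as zerovalent palladium source, THF, rt to 50 °C) should then replace iodine by methyl with retention of alkene geometry, and the route is rejoined at 23.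

Step 4. Ethenolysis of the branched internal alkene may stall at the metathesis equilibrium, and ruthenium hydride formed on catalyst decay may shift the double bond. The fallback cleaves and rebuilds the alkene instead. It sets out from 9: ozonolysis (O3, CH2Cl2/MeOH, −78 °C; PPh3) removes the propenyl terminus, and the hydroxy aldehyde should close to the lactol (3R,4S)-3-methyl-4-[3-(TBS-oxy)propyl]oxolan-2-ol F4. Wittig methylenation of the lactol (Ph3PCH3Br, KOt-Bu, THF, 0 °C, kept cold to limit epimerisation at C4) should then deliver the vinyl group, and the route is rejoined at 11.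

Further compounds
F1 | step 17 | methyl (3S,3aS)-6-hydroxy-3,8-dimethyl-1,2,3,3a,4,5,6,7-octahydroazulene-5-carboxylate (C5/C6 diastereomer mixture, azulene locants) | CC1=C2CC[C@H](C)[C@@H]2CC(C(=O)OC)C(O)C1
F2 | step 17 | methyl (3S,3aS)-3,8-dimethyl-6-oxo-1,2,3,3a,4,5,6,7-octahydroazulene-5-carboxylate | CC1=C2CC[C@H](C)[C@@H]2CC(C(=O)OC)C(=O)C1
F3 | step 10 | tert-butyl(3-{(1S,2E,5S)-2-[1-iodo-3-(oxan-2-yloxy)propylidene]-5-methylcyclopentyl}propoxy)dimethylsilane | I/C(CCOC2CCCCO2)=C1\CC[C@H](C)[C@@H]1CCCO[Si](C)(C)C(C)(C)C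
F4 | step 4 | (3R,4S)-3-methyl-4-[3-(TBS-oxy)propyl]oxolan-2-ol (anomer mixture) | OC1OC[C@@H](CCCO[Si](C)(C)C(C)(C)C)[C@H]1C
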